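## Structural features

- The target is numbered C1–C15 from the alkyne terminus. It is a cis-fused 2,6-dioxabicyclo[3.3.0]octane: ring A (O, C7, C8, C9, C10) and ring B (O, C9, C10, C11, C12) share the C9–C10 bond, with H9 and H10 on the convex face.
- C8 (S, bromide), C9 (R) and C10 (S) are three contiguous stereocentres. C12 (R) and the side-chain carbon C13 (S, bromide) form a second adjacent pair. The C8 bromide and the 1-bromopropyl group both stand on the convex face, with C8–Br trans to the C9–O bond and C12/C13 erythro.
- C7 is the oxygen-bearing end of an exocyclic trisubstituted enol ether C6=C7. The chain continues through the doubly allylic C5H2 into a (3Z)-enyne.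
- The enol ether is 6E: C5 is trans to the ring oxygen and cis to C8. This is the more crowded arrangement. It is also the opposite of what anti hydroalkoxylation of a C6≡C7 alkyne, alkylidenation of a C7 lactone, or equilibration would deliver.
- Several groups are fragile: the enol ether (acid, any Br+ source), the allylic C8 bromide (loss of HBr leads on to a furan), C5H2 (base), the secondary bromides (strong base, reducing or zerovalent metals) and the terminal alkyne.
- The real difficulty is ring A. It must be closed with the 6E geometry, next to a C8 heteroatom and with the correct C10 configuration, without exposing the enol ether to the brominating agent that C13 needs.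
- The key step exploits the segment C4–C5–C6=C7(O)–C8(X) with C5 and C8 cis. This is exactly the atom pattern of the enolate of a 2H-pyran-3(6H)-one (temporary ring C: O8, C8, C7, C6, C5, C4), which is the oxidative ring-expansion product of a 2-furyl carbinol. A flat furan (C4–C7) can therefore become a ring that locks the geometry, masks the C4 aldehyde and holds the C8 oxygen for the final inversion to bromide.

## Logic of the disconnections

**24 to 23.** The C8–Br bond is cut. The allylic bromide is the most fragile group and belongs at the end. An endo alcohol at C8 gives the exo bromide by one SN2 inversion from the open convex face. The gain is that every earlier step handles an oxygen at C8. The demand is a non-acidic displacement without SN2' attack at C6 and without E2 across C8–C9.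

**23 to 22 to 16 + 19.** The C–Si bond and then the C3=C4 bond are cut. Removing C1–C3 leaves a C4 aldehyde and the C8 hydroxyl, which recombine as a cyclic hemiacetal (ring C). The gain is that the isomerisation-prone β,γ-unsaturated aldehyde is stored in a ring, and that ring holds C5 and C8 cis. The demand is a Z-selective olefination that works on a lactol.

**16 to 15.** Only the O–Si bond at C4 changes. The lactol needs a mask that survives hydride and enolate chemistry and leaves under near-neutral conditions, because the enol ether excludes acid.

**15 to 13 (key).**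
- Cut: the O–C10 bond of ring A is cut and the C5 hydrogen is removed, which returns the C5=C6–C7=O enone and a C10 bromide.
- In one sentence: ring A is closed by O-alkylation of the ring-locked enolate released by conjugate reduction of 13.
- Reason: inside ring C the enolate can have only one geometry and one regiochemistry.
- Gain: ring A, the A/B fusion, C10 and the 6E geometry all fall away together.
- Demand: 1,4-hydride delivery, a leaving group at C10 trans to the C8 substituent, and no enolate equilibration.

**13 to 12 to 10.** The O–Si bond is cut. In ring B the O–C12 and C13–Br bonds are cut. In ring C the C4–O8 bond, the C4–OH bond and the C7 carbonyl oxygen are removed, which returns a furan. Both oxidations use the same Br+ source and differ widely in rate. The gain is two rings and two stereocentres traded for an acyclic furyl bromodiol with an E-alkene. The demand is furan oxidation before alkene activation, and 2,5-trans/2,4-cis closure of ring B.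

**10 to 9 to 8.** The C10–Br bond is cut back to a C9–C10 epoxide, and the C8–H bond back to a ketone. The epoxide supplies the C9 oxygen and, by inversion, the leaving group at C10 without any protecting group. It also directs the C8 reduction. The demand is distal (C10) opening and anti reduction.

**8 to 7.** Both C–O bonds of the epoxide are cut. The acyl furan makes C9=C10 the only electron-poor alkene, so a nucleophilic asymmetric epoxidation is chemoselective and sets the absolute configuration of the whole route.

**7 to 6 + 4.** C9=C10 is cut, which splits the skeleton into a C4–C9 and a C10–C15 piece. The demand is neutral conditions, because both 6 and 7 can slip into conjugation under base.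

**4 to 1 + 2, 6 to 5, 19 to 17.** A C–P bond, an oxidation level and a C–Si bond are cut. All end at commercial materials.

## Other disconnections considered

**Alternative 1:** this is the first idea that comes to mind.
- Cut: O–C7 of ring A, back to the alkynol A1.
- Forward key step: 5-exo-dig hydroalkoxylation of C6≡C7 by the C10 hydroxyl with AuCl(PPh3)/AgOTf or PdCl2(MeCN)2.
- Ground for rejection: carbophilic activation enforces anti addition of oxygen and metal (later hydrogen). C5 therefore ends cis to the ring oxygen, which is the 6Z isomer A2, and nothing in the mechanism can reverse this.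
- Further problems: the propargylic C8 bromide is exposed to the same π-acids, and the C1≡C2 and C3=C4 units compete for the catalyst.
- The chosen plan fixes the geometry by ring membership rather than by selectivity.

**Alternative 2:**
- Cut: C6=C7, back to the α-bromo bicyclic lactone A3 and a C1–C6 ylide, sulfone or gem-dibromide.
- Forward key step: carbonyl olefination of the lactone, either of Wittig or Julia type or with TiCl4/Zn/TMEDA.
- Ground for rejection: A3 itself is easy to reach by oxa-Michael closure on a butenolide followed by convex-face bromination. The decisive step, however, has no element that favours 6E, since steric approach places C5 next to oxygen.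
- Further problems: A3 carries an acidic H8 and a reducible C–Br bond, and neither tolerates basic ylides or low-valent titanium. The C1–C6 reagent has its own acidic C5H2.
- A protected C8 alcohol and an isomer separation would be needed, at a higher step count.

**Alternative 3:**
- Cut: C5–C6.
- Forward key step: anti iodoetherification of the terminal alkynol A4 to the (E)-iodomethylene compound A5, then sp2–sp3 coupling with the (Z)-allyl bromide A6.
- Merit: the geometry is right in principle, since iodine is trans to oxygen and the coupling proceeds with retention.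
- Ground for rejection: the coupling needs zerovalent palladium or a cuprate next to an allylic C8–O bond and could never be run with the C8 bromide in place. The Z-allyl partner passes through a π-allyl species that can relax to E or couple at C3.
- Step economy: a C8 protecting group and a separate synthesis of A6 are required. Ring closure and chain attachment remain two operations and set no stereocentre, whereas step 9 sets C10 as well.

Key step: step 9

Remark on numbering: atoms keep the target numbering C1–C15 in all intermediates, and O8 is the oxygen on C8.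
Assumption: 11–16 and F1 are carried as mixtures of anomers at C4. This centre is left undefined in the SMILES because it becomes the sp2 carbon C4 in step 12.

## Steps

Step 1
Reactants: 1 2-bromo-1-(furan-2-yl)ethan-1-one; 2 triphenylphosphine
Product: 4 1-(furan-2-yl)-2-(triphenyl-λ5-phosphanylidene)ethan-1-one, via phosphonium bromide 3 (not isolated)
Conditions: toluene, rt; then aq. NaOH, CH2Cl2
Reagents that add atoms: none
Why: SN2 quaternisation of an α-bromo ketone followed by deprotonation of the acidic phosphonium salt is the standard preparation of a stabilised keto ylide.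

Step 2
Reactants: 5 (E)-hex-3-en-1-ol
Product: 6 (E)-hex-3-enal
Conditions: IBX, DMSO–THF, rt; used at once
Reagents that add atoms: none
Why: IBX oxidation is neutral and stops at the aldehyde, so the β,γ-double bond should stay in place and remain E.

Step 3
Reactants: 6 (E)-hex-3-enal; 4 1-(furan-2-yl)-2-(triphenyl-λ5-phosphanylidene)ethan-1-one
Product: 7 (2E,5E)-1-(furan-2-yl)octa-2,5-dien-1-one
Conditions: CH2Cl2, rt
Reagents that add atoms: none
Why: A Wittig reaction of a stabilised ylide is E-selective and needs no added base, which protects the doubly allylic C11H2 of the skipped dienone.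

Step 4
Reactants: 7 (2E,5E)-1-(furan-2-yl)octa-2,5-dien-1-one
Product: 8 furan-2-yl{(2R,3S)-3-[(2E)-pent-2-en-1-yl]oxiran-2-yl}methanone (9R,10S)
Conditions: La(OiPr)3 (5 mol %), (S)-BINOL (5 mol %), Ph3As=O (5 mol %), t-BuOOH (decane), 4 Å MS, THF, rt
Reagents that add atoms: tert-butyl hydroperoxide, CC(C)(C)OO
Why: In this catalytic asymmetric Weitz–Scheffer-type epoxidation the lanthanum-bound peroxide adds only to the electron-poor C9=C10, so C12=C13 and the deactivated acyl furan stay untouched. The binaphtholate pocket selects the enone face, with (S)-BINOL as the enantiomer expected to give 9R,10S, and the trans geometry is retained.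

Step 5
Reactants: 8 furan-2-yl{(2R,3S)-3-[(2E)-pent-2-en-1-yl]oxiran-2-yl}methanone
Product: 9 (R)-furan-2-yl{(2S,3S)-3-[(2E)-pent-2-en-1-yl]oxiran-2-yl}methanol (8R,9S,10S)
Conditions: NaBH4, CeCl3·7H2O, MeOH, −78 °C
Reagents that add atoms: none
Why: This is a Luche reduction of an α,β-epoxy ketone. Cerium bridges the carbonyl and epoxide oxygens and hydride enters from the face away from C10, which should give the anti (erythro) epoxy alcohol and so set C8 from C9.

Step 6
Reactants: 9 (R)-furan-2-yl{(2S,3S)-3-[(2E)-pent-2-en-1-yl]oxiran-2-yl}methanol
Product: 10 (1R,2S,3R,5E)-3-bromo-1-(furan-2-yl)oct-5-ene-1,2-diol (8R,9S,10R)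
Conditions: Ti(OiPr)4 (1.5 equiv), Et2NH·HBr (1.5 equiv), CH2Cl2, 0 °C to rt
Reagents that add atoms: diethylammonium bromide, CC[NH2+]CC.[Br-]
Why: In this titanium-alkoxide-mediated opening of a 2,3-epoxy alcohol the metal binds the C8 alkoxide and the epoxide oxygen, and bromide attacks the distal carbon C10 with inversion. This frees the C9 hydroxyl and installs the C10 leaving group anti to it, while the adjacent C–O dipoles disfavour ionisation at the furfuryl position.

Step 7
Reactants: 10 (1R,2S,3R,5E)-3-bromo-1-(furan-2-yl)oct-5-ene-1,2-diol
Product: 12 (2R)-2-{(2S,3R,5R)-3-bromo-5-[(1S)-1-bromopropyl]oxolan-2-yl}-6-hydroxy-2H-pyran-3(6H)-one, via alkenyl pyranone lactol 11 (not isolated)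
Conditions: NBS (1.05 equiv), NaHCO3, THF–H2O (4:1), 0 °C; then NBS (1.1 equiv), 0 °C to rt, dark
Reagents that add atoms: N-bromosuccinimide, O=C1CCC(=O)N1Br; water, O
Why: The alkyl furan is far more nucleophilic than the alkene, so the first equivalent effects the Achmatowicz rearrangement (ring C, with C8 retained). The second equivalent then triggers 5-exo bromoetherification of the E-alkene by the C9 hydroxyl (ring B). Anti addition gives the erythro C12/C13 pair, and a chair-like transition state with the C9 substituent, the C10 bromide and the alkene all pseudo-equatorial should give the 2,5-trans, 2,4-cis oxolane (12R,13S).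

Step 8
Reactants: 12 (2R)-2-{(2S,3R,5R)-3-bromo-5-[(1S)-1-bromopropyl]oxolan-2-yl}-6-hydroxy-2H-pyran-3(6H)-one
Product: 13 (2R)-2-{(2S,3R,5R)-3-bromo-5-[(1S)-1-bromopropyl]oxolan-2-yl}-6-[(tert-butyldimethylsilyl)oxy]-2H-pyran-3(6H)-one
Conditions: TBSCl, imidazole, CH2Cl2, 0 °C
Reagents that add atoms: tert-butyldimethylsilyl chloride, CC(C)(C)[Si](C)(C)Cl
Why: The lactol is the only hydroxyl left, so silylation is unambiguous. The silyl acetal resists hydride and enolate and can later be removed without acid.

Step 9
Reactants: 13 (2R)-2-{(2S,3R,5R)-3-bromo-5-[(1S)-1-bromopropyl]oxolan-2-yl}-6-[(tert-butyldimethylsilyl)oxy]-2H-pyran-3(6H)-one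
Product: 15 tricyclic enol ether silyl acetal (8R,9R,10S,12R,13S; rings A and B of the target fused through C7–C8 to ring C = O8–C4H(OTBS)–C5H2–C6H=C7), via potassium enolate 14 (not isolated)
Conditions: K[HB(s-Bu)3] (1.05 equiv), THF, −78 °C; then DMPU, 18-crown-6, −78 °C to rt (0.01 M); pH 8 work-up
Reagents that add atoms: none
Why: K[HB(s-Bu)3] delivers hydride to the unsubstituted β-carbon C5 of the enone (the carbonyl C7 is shielded by the branched C8), so enolate 14 forms regiospecifically with C6=C7 inside ring C and the oxygen on C7. On warming, this oxygen displaces the C10 bromide from the face opposite to bromine and closes ring A in the 5-exo-tet mode; attack through C6 would be a 5-(enolendo)-exo-tet closure in which the enolate π-orbital cannot reach the back lobe of the C10–Br bond, so the ambident anion can react only at oxygen. The closest known reaction types are the reductive alkylation of enones with trialkylborohydrides and the O-cyclisation of γ-halo ketone enolates to 2-alkylidene oxolanes. C10 is the only stereocentre made: it is inverted (10R bromide to 10S ether), and because the nucleophile hangs from the C8 substituent on the lower face of C9 while bromine stands on the upper face, only the cis-fused A/B system can form. The C6=C7 geometry is not a matter of selectivity, since C5 and C8 are both members of the six-membered ring C and must be cis, which is the 6E arrangement once ring C is opened. Three selectivities are needed: 1,4- over 1,2-reduction (bulky hydride, free β-position), C10–Br over C13–Br (five- against seven-membered transition state), and no proton transfer to the C8 enolate, which would expel the ring B oxygen or close a cyclopropane (aprotic medium, all ketone consumed at −78 °C before warming, high dilution). DMPU and 18-crown-6 loosen the potassium ion pair and the weak contact with B(s-Bu)3 and so favour reaction at oxygen. The step thus settles ring A, the A/B fusion, C10 and the enol ether geometry in one operation, with the C8 oxygen already in place for step 14.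

Step 10
Reactants: 15 tricyclic enol ether silyl acetal
Product: 16 tricyclic enol ether lactol (8R,9R,10S,12R,13S; C4–OH)
Conditions: n-Bu4NF, AcOH (1:1), THF, 0 °C
Reagents that add atoms: none
Why: Fluoride cleaves the silyl acetal, and the buffer keeps the medium close to neutral. The enol ether should therefore not be protonated, and the lactolate should not linger in its open, isomerisation-prone aldehyde form.

Step 11
Reactants: 17 1-(triisopropylsilyl)prop-1-yne
Product: 19 1,3-bis(triisopropylsilyl)prop-1-yne, via propargyllithium 18 (not isolated)
Conditions: n-BuLi, THF, −20 °C; i-Pr3SiOTf, −78 °C to rt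
Reagents that add atoms: triisopropylsilyl trifluoromethanesulfonate, CC(C)[Si](OS(=O)(=O)C(F)(F)F)(C(C)C)C(C)C
Why: Propargylic lithiation followed by C-silylation is the standard route to the Peterson reagent for Z-enynes.

Step 12
Reactants: 16 tricyclic enol ether lactol; 19 1,3-bis(triisopropylsilyl)prop-1-yne
Product: 22 (2E,3R,3aS,5R,6aS)-5-[(1S)-1-bromopropyl]-2-[(3Z)-6-(triisopropylsilyl)hex-3-en-5-yn-1-ylidene]hexahydrofuro[3,2-b]furan-3-ol, via lithiated bis-silylpropyne 20 (not isolated), via open-chain hydroxy aldehyde 21 (not isolated)
Conditions: 19 (2.5 equiv), n-BuLi (2.4 equiv), THF, −20 °C; then 16, −78 to −20 °C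
Reagents that add atoms: none
Why: In this Peterson olefination one equivalent of 20 deprotonates the lactol, which opens to 21, and a second equivalent adds to the aldehyde. The bulky silyl groups bias the addition toward the β-oxidosilane whose spontaneous syn elimination gives the Z-enyne. Ring C is opened in the process, which leaves C6=C7 as 6E and frees the endo C8 hydroxyl.

Step 13
Reactants: 22 silylated Z-enyne alcohol
Product: 23 (2E,3R,3aS,5R,6aS)-5-[(1S)-1-bromopropyl]-2-[(3Z)-hex-3-en-5-yn-1-ylidene]hexahydrofuro[3,2-b]furan-3-ol
Conditions: n-Bu4NF, THF, 0 °C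
Reagents that add atoms: none
Why: Fluoride protodesilylation of the alkynylsilane is run before the allylic bromide exists, so the only halide exposed is the unactivated C13 bromide.

Step 14
Reactants: 23 (2E,3R,3aS,5R,6aS)-5-[(1S)-1-bromopropyl]-2-[(3Z)-hex-3-en-5-yn-1-ylidene]hexahydrofuro[3,2-b]furan-3-ol
Product: 24 (2E,3S,3aR,5R,6aS)-3-bromo-5-[(1S)-1-bromopropyl]-2-[(3Z)-hex-3-en-5-yn-1-ylidene]hexahydrofuro[3,2-b]furan (target)
Conditions: CBr4, PPh3, 2,6-di-tert-butylpyridine, CH2Cl2, −20 to 0 °C
Reagents that add atoms: tetrabromomethane, BrC(Br)(Br)Br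
Why: In the Appel reaction the endo alkoxyphosphonium group leaves toward the concave face while bromide enters from the open convex face, so C8 is inverted (8R alcohol to 8S bromide). The oxygen on the central carbon C7 does not stabilise an allyl cation, which favours direct SN2, and the hindered base removes traces of HBr.

## Compound list

1 | 2-bromo-1-(furan-2-yl)ethan-1-one | O=C(CBr)c1ccco1 | starting material
2 | triphenylphosphine | c1ccc(cc1)P(c1ccccc1)c1ccccc1 | starting material
3 | [2-(furan-2-yl)-2-oxoethyl]triphenylphosphonium bromide | O=C(C[P+](c1ccccc1)(c1ccccc1)c1ccccc1)c1ccco1.[Br-] | intermediate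
4 | 1-(furan-2-yl)-2-(triphenyl-λ5-phosphanylidene)ethan-1-one | O=C(C=P(c1ccccc1)(c1ccccc1)c1ccccc1)c1ccco1 | intermediate
5 | (E)-hex-3-en-1-ol | CC/C=C/CCO | starting material
6 | (E)-hex-3-enal | CC/C=C/CC=O | intermediate
7 | (2E,5E)-1-(furan-2-yl)octa-2,5-dien-1-one | CC/C=C/C/C=C/C(=O)c1ccco1 | intermediate
8 | furan-2-yl{(2R,3S)-3-[(2E)-pent-2-en-1-yl]oxiran-2-yl}methanone | O=C(c1ccco1)[C@@H]1O[C@H]1C/C=C/CC | intermediate
9 | (R)-furan-2-yl{(2S,3S)-3-[(2E)-pent-2-en-1-yl]oxiran-2-yl}methanol | O[C@@H](c1ccco1)[C@@H]1O[C@H]1C/C=C/CC | intermediate
10 | (1R,2S,3R,5E)-3-bromo-1-(furan-2-yl)oct-5-ene-1,2-diol | O[C@@H](c1ccco1)[C@H](O)[C@H](Br)C/C=C/CC | intermediate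
11 | (2R)-2-[(1S,2R,4E)-2-bromo-1-hydroxyhept-4-en-1-yl]-6-hydroxy-2H-pyran-3(6H)-one | OC1C=CC(=O)[C@H](O1)[C@H](O)[C@H](Br)C/C=C/CC | intermediate
12 | (2R)-2-{(2S,3R,5R)-3-bromo-5-[(1S)-1-bromopropyl]oxolan-2-yl}-6-hydroxy-2H-pyran-3(6H)-one | OC1C=CC(=O)[C@H](O1)[C@@H]1O[C@@H]([C@@H](Br)CC)C[C@H]1Br | intermediate
13 | 6-O-tert-butyldimethylsilyl ether of 12 | CC(C)(C)[Si](C)(C)OC1C=CC(=O)[C@H](O1)[C@@H]1O[C@@H]([C@@H](Br)CC)C[C@H]1Br | intermediate
14 | potassium enolate (C6=C7–O−) from 1,4-reduction of 13 | [K+].CC(C)(C)[Si](C)(C)OC1CC=C([O-])[C@H](O1)[C@@H]1O[C@@H]([C@@H](Br)CC)C[C@H]1Br | intermediate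
15 | tricyclic enol ether silyl acetal (8R,9R,10S,12R,13S) | CC(C)(C)[Si](C)(C)OC1CC=C2O[C@H]3C[C@H]([C@@H](Br)CC)O[C@H]3[C@H]2O1 | intermediate
16 | tricyclic enol ether lactol (8R,9R,10S,12R,13S) | OC1CC=C2O[C@H]3C[C@H]([C@@H](Br)CC)O[C@H]3[C@H]2O1 | intermediate
17 | 1-(triisopropylsilyl)prop-1-yne | CC#C[Si](C(C)C)(C(C)C)C(C)C | starting material
18 | 3-lithio-1-(triisopropylsilyl)prop-1-yne | [Li]CC#C[Si](C(C)C)(C(C)C)C(C)C | intermediate
19 | 1,3-bis(triisopropylsilyl)prop-1-yne | CC(C)[Si](CC#C[Si](C(C)C)(C(C)C)C(C)C)(C(C)C)C(C)C | intermediate
20 | 3-lithio-1,3-bis(triisopropylsilyl)prop-1-yne | [Li]C(C#C[Si](C(C)C)(C(C)C)C(C)C)[Si](C(C)C)(C(C)C)C(C)C | intermediate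
21 | open-chain hydroxy aldehyde, (3E)-3-{(3R,3aS,5R,6aS)-5-[(1S)-1-bromopropyl]-3-hydroxyhexahydrofuro[3,2-b]furan-2-ylidene}propanal | O=CC/C=C1/O[C@H]2C[C@H]([C@@H](Br)CC)O[C@H]2[C@H]1O | intermediate
22 | (2E,3R,3aS,5R,6aS)-5-[(1S)-1-bromopropyl]-2-[(3Z)-6-(triisopropylsilyl)hex-3-en-5-yn-1-ylidene]hexahydrofuro[3,2-b]furan-3-ol | CC(C)[Si](C#C/C=C\C/C=C1/O[C@H]2C[C@H]([C@@H](Br)CC)O[C@H]2[C@H]1O)(C(C)C)C(C)C | intermediate
23 | (2E,3R,3aS,5R,6aS)-5-[(1S)-1-bromopropyl]-2-[(3Z)-hex-3-en-5-yn-1-ylidene]hexahydrofuro[3,2-b]furan-3-ol | C#C/C=C\C/C=C1/O[C@H]2C[C@H]([C@@H](Br)CC)O[C@H]2[C@H]1O | intermediate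
24 | (2E,3S,3aR,5R,6aS)-3-bromo-5-[(1S)-1-bromopropyl]-2-[(3Z)-hex-3-en-5-yn-1-ylidene]hexahydrofuro[3,2-b]furan | C#C/C=C\C/C=C1/O[C@H]2C[C@H]([C@@H](Br)CC)O[C@H]2[C@@H]1Br | target

## Step count and least certain steps

Total: 14 steps. Longest linear sequence: 12 steps (5 through steps 2–10 and 12–14). Steps 1 and 11 are side branches.

**Step 9 (key).**
- The most likely failures are hydride addition to the carbonyl instead of C5, and a ring closure that is too slow at the secondary, β-oxygenated C10.
- A slow closure leaves time for proton transfer to the C8 side. That would be followed by β-elimination of the ring B oxygen or by three-membered ring closure, or by E2 loss of HBr across C10–C11.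
- Coordination of the borane by-product to the enolate oxygen could slow the closure further.
- The fallback sets out from 13 and returns at 15. Reduction and closure are separated, and the borane-associated metal enolate is replaced by a metal-free one.
- RhCl(PPh3)3-catalysed 1,4-hydrosilylation with Et3SiH would give the isolable triethylsilyl enol ether F1. One equivalent of anhydrous [(Me2N)3S][Me3SiF2] in THF at low temperature would then unmask a naked enolate. The enol silane is far more labile than the silyl acetal, and the enolate cyclises at oxygen as before.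

**Step 7.**
- Water may compete with the C9 hydroxyl for the bromonium ion.
- Facial selectivity at C12 may be incomplete.
- Acid-induced ketalisation between the C9 hydroxyl and C4 may occur.
- Over-bromination is possible while furan oxidation is still running.
- The fallback sets out from 10 and returns at 12. The furan is oxidised without any bromine electrophile (O2, hν, rose bengal, MeOH, −78 °C, then Me2S) and 11 is isolated. Ring B is then closed separately under anhydrous conditions with 2,4,4,6-tetrabromocyclohexa-2,5-dienone in MeCN.
- This fallback makes no compound outside the list (F0).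

**Step 4.**
- The basic lanthanum alkoxide may deprotonate the doubly allylic C11H2, so that C9=C10 migrates into conjugation with C12=C13 before epoxidation.
- Enantioselectivity for a heteroaryl ketone may be insufficient.
- The fallback sets out from 6 and returns at 8, and it moves the asymmetric step to a base-insensitive allylic alcohol.
- Wittig reaction of 6 with Ph3P=CHCO2Et would give ethyl (2E,5E)-octa-2,5-dienoate F2, and i-Bu2AlH would reduce it to (2E,5E)-octa-2,5-dien-1-ol F3.
- Sharpless asymmetric epoxidation (Ti(OiPr)4, L-(+)-diethyl tartrate, t-BuOOH, 4 Å MS, −20 °C) would give the (2S,3S)-epoxy alcohol F4, and IBX would oxidise it to the epoxy aldehyde F5.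
- 2-Furyllithium would add to F5 to give 9 together with its C8 epimer F6, and MnO2 would oxidise the mixture to 8.

**Step 12.**
- The basic reagent may enolise the open aldehyde at C5, which would move the double bond into conjugation.
- The lactol may open sluggishly at low temperature.
- Z-selectivity may erode.
- The fallback sets out from 16 and returns at 23. It builds the enyne by cross-coupling instead of by direct olefination with a C3 carbanion.
- Stork–Zhao olefination ([Ph3PCH2I]I, NaN(SiMe3)2, THF–DMPU, −78 °C) would give the (Z)-vinyl iodide F7. At this stage the C8 hydroxyl is not a leaving group for zerovalent palladium.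
- Sonogashira coupling with trimethylsilylacetylene (Pd(PPh3)4, CuI, Et2NH) would give the trimethylsilyl enyne F8, and K2CO3 in MeOH would release 23.

**Step 14.**
- Bromide may attack at C6 (SN2').
- E2 loss across C8–C9 with subsequent aromatisation of ring A is possible.
- Partial ionisation would erode configuration.
- Adventitious HBr may protonate the enol ether.
- The fallback sets out from 23 and returns at 24. Activation and displacement are separated under salt-only conditions.
- ClCH2SO2Cl with 2,6-lutidine at −20 °C would give the chloromethanesulfonate F9, which n-Bu4NBr in toluene would displace with inversion. No phosphonium species and no acid would be present.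

## Further compounds

F1 | step 9 | triethylsilyl enol ether of the 1,4-reduced pyranone (C6=C7–OSiEt3) | CC[Si](CC)(CC)OC1=CCC(O[Si](C)(C)C(C)(C)C)O[C@@H]1[C@@H]1O[C@@H]([C@@H](Br)CC)C[C@H]1Br
F0 | step 7 | none | none
F2 | step 4 | ethyl (2E,5E)-octa-2,5-dienoate | CCOC(=O)/C=C/C/C=C/CC
F3 | step 4 | (2E,5E)-octa-2,5-dien-1-ol | OC/C=C/C/C=C/CC
F4 | step 4 | {(2S,3S)-3-[(2E)-pent-2-en-1-yl]oxiran-2-yl}methanol | OC[C@@H]1O[C@H]1C/C=C/CC
F5 | step 4 | (2R,3S)-3-[(2E)-pent-2-en-1-yl]oxirane-2-carbaldehyde | O=C[C@@H]1O[C@H]1C/C=C/CC
F6 | step 4 | (S)-furan-2-yl{(2S,3S)-3-[(2E)-pent-2-en-1-yl]oxiran-2-yl}methanol (C8 epimer of 9) | O[C@H](c1ccco1)[C@@H]1O[C@H]1C/C=C/CC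
F7 | step 12 | (2E,3R,3aS,5R,6aS)-5-[(1S)-1-bromopropyl]-2-[(3Z)-4-iodobut-3-en-1-ylidene]hexahydrofuro[3,2-b]furan-3-ol | I/C=C\C/C=C1/O[C@H]2C[C@H]([C@@H](Br)CC)O[C@H]2[C@H]1O
F8 | step 12 | trimethylsilyl analogue of 22 | C[Si](C)(C)C#C/C=C\C/C=C1/O[C@H]2C[C@H]([C@@H](Br)CC)O[C@H]2[C@H]1O
F9 | step 14 | C8 chloromethanesulfonate of 23 | C#C/C=C\C/C=C1/O[C@H]2C[C@H]([C@@H](Br)CC)O[C@H]2[C@H]1OS(=O)(=O)CCl
A1 | alternative 1 | ring B alkynol with C10–OH, propargylic C8 bromide and the C6≡C7 alkyne bearing the (Z)-enyne | C#C/C=C\CC#C[C@@H](Br)[C@@H]1O[C@@H]([C@@H](Br)CC)C[C@@H]1O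
A2 | alternative 1 | 6Z isomer of the target | C#C/C=C\C/C=C1\O[C@H]2C[C@H]([C@@H](Br)CC)O[C@H]2[C@@H]1Br
A3 | alternative 2 | (3S,3aR,5R,6aS)-3-bromo-5-[(1S)-1-bromopropyl]tetrahydrofuro[3,2-b]furan-2(3H)-one | O=C1O[C@H]2C[C@H]([C@@H](Br)CC)O[C@H]2[C@@H]1Br
A4 | alternative 3 | ring B terminal alkynol with C10–OH and C8–OTBS | C#C[C@H](O[Si](C)(C)C(C)(C)C)[C@@H]1O[C@@H]([C@@H](Br)CC)C[C@@H]1O
A5 | alternative 3 | (E)-2-(iodomethylene) bicycle with C8–OTBS | I/C=C1/O[C@H]2C[C@H]([C@@H](Br)CC)O[C@H]2[C@H]1O[Si](C)(C)C(C)(C)C
A6 | alternative 3 | [(3Z)-5-bromopent-3-en-1-yn-1-yl]trimethylsilane | C[Si](C)(C)C#C/C=C\CBr
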